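**Retrosynthetic overview** (labdane numbering throughout)

1. Target 18 ⇐ diol 17 ⇐ enyne alcohol 14. The (E)-C13=C14 unit with C16 and C15 comes from a terminal alkyne by methylalumination and hydroxymethylation; C17 comes from the Δ7 enol triflate 13 of bicyclic ketone 11.
2. Ring B of 11 is closed by the C6–C7 bond: the α-keto radical at C7 of bromomethyl ketone 10 adds 6-endo to the exocyclic C5=C6 methylene on ring A, and hydrogen-atom transfer to C5 sets the trans ring fusion.
3. Enabling feature: the C7=C8 alkene of ring B that carries the oxygenated C17 is the retron of a C8 ketone, which makes C7 a radical site. C6 is the free terminus of a methylene whose inner carbon C5 lies between the quaternary C4 and C10 of ring A, so only six-membered closure is open and the axial methyls on C4 and C10 screen one face of C5.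
4. 10 ⇐ acid 7 ⇐ enantioselective Ireland–Claisen rearrangement of β-cyclogeranyl hex-5-ynoate 4, which forms the C9–C10 bond, both stereocenters and the C5=C6 methylene at once; 4 ⇐ β-cyclocitral 1 + hex-5-ynoic acid 3.
5. Ring order: ring A is bought with 1; ring B is formed in step 5.

Key step: step 5

Remark: the (4R,5R)-configured boron controller is assumed to give 7 with the configuration shown; if the sense of induction is the opposite, its (4S,5S) antipode is used and nothing else changes.

**Route**

Step 1
Reactants: 1 β-cyclocitral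
Product: 2 β-cyclogeraniol
Conditions: NaBH4, CeCl3·7H2O, MeOH, 0 °C
Reagents that add atoms: none
Why: Luche reduction should deliver hydride 1,2 to the hindered conjugated aldehyde and leave the tetrasubstituted alkene in place; no stereocenter is formed.

Step 2
Reactants: 2 β-cyclogeraniol; 3 hex-5-ynoic acid
Product: 4 (2,6,6-trimethylcyclohex-1-en-1-yl)methyl hex-5-ynoate
Conditions: DCC, DMAP (cat.), CH2Cl2, 0 °C → rt
Reagents that add atoms: none
Why: Steglich esterification should acylate the primary allylic alcohol under neutral conditions that avoid ionization of the allylic C–O bond; no stereocenter is formed.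

Step 3
Reactants: 4 (2,6,6-trimethylcyclohex-1-en-1-yl)methyl hex-5-ynoate
Product: 7 (2R)-2-[(1R)-1,3,3-trimethyl-2-methylidenecyclohexyl]hex-5-ynoic acid, via boron ketene acetal 5 (not isolated), via acyloxyborane 6 (not isolated)
Conditions: (4R,5R)-2-bromo-4,5-diphenyl-1,3-bis{[3,5-bis(trifluoromethyl)phenyl]sulfonyl}-1,3,2-diazaborolidine (1.2 equiv), i-Pr2NEt, CH2Cl2, −78 °C; then −20 °C → rt; aq. work-up
Reagents that add atoms: none
Why: In this enantioselective Ireland–Claisen rearrangement, soft enolization should give the boron ketene acetal with the alkyl chain cis to O–B, whose chair [3,3] transition state (ring methyl axial, both chains equatorial) joins C9 to C10 with the labdane relative configuration while the C2-symmetric sulfonamide ligand selects the enolate face and so fixes the absolute configuration at the quaternary C10 and at C9, and the allylic transposition unveils the exocyclic C5=C6 methylene.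

Step 4
Reactants: 7 (2R)-2-[(1R)-1,3,3-trimethyl-2-methylidenecyclohexyl]hex-5-ynoic acid
Product: 10 (3R)-1-bromo-3-[(1R)-1,3,3-trimethyl-2-methylidenecyclohexyl]hept-6-yn-2-one, via acid chloride 8 (not isolated), via diazoketone 9 (not isolated)
Conditions: (COCl)2, DMF (cat.), CH2Cl2, 0 °C → rt; concentrate; Me3SiCHN2 (2.5 equiv), THF/MeCN, 0 °C; then 48% aq. HBr, 0 °C, short contact
Reagents that add atoms: (trimethylsilyl)diazomethane C[Si](C)(C)C=[N+]=[N-]; hydrogen bromide Br
Why: Acylation of the diazomethane surrogate by the acid chloride (first stage of the Arndt–Eistert sequence) and hydrobromination of the α-diazo ketone (Nierenstein-type) should give the bromomethyl ketone, adding C7, without touching the alkene, the alkyne or the two stereocenters.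

Step 5
Reactants: 10 (3R)-1-bromo-3-[(1R)-1,3,3-trimethyl-2-methylidenecyclohexyl]hept-6-yn-2-one
Product: 11 (1R,4aS,8aS)-1-(but-3-yn-1-yl)-5,5,8a-trimethyloctahydronaphthalen-2(1H)-one
Conditions: Bu3SnH (1.2 equiv) and AIBN (0.1 equiv) added over 8 h by syringe pump, benzene (0.005 M), 80 °C
Reagents that add atoms: none
Why: Bu3Sn• abstracts bromine from 10 to give the electrophilic 2-oxoalkyl radical at C7, which adds to the methylene terminus C6 and so forms the C6–C7 bond and the tertiary C5 radical, which takes hydrogen from Bu3SnH and carries the chain. The closest known reaction type is the reductive tin hydride cyclization of α-halo ketones and β-keto esters onto 1,1-disubstituted alkenes that is used to build decalones. Ring B closes in the 6-endo-trig mode, because the 5-exo mode would have to form a bond to C5, which is fully substituted and lies between the quaternary C4 and C10, and would place the carbonyl carbon in a five-membered transition ring. The new stereocenter C5 is set in the hydrogen-atom transfer, which should come from the α face opposite to the axial methyl groups on C10 and C4 and give the trans ring fusion; C9 keeps its configuration from step 3 and, being α to the new ketone with its chain equatorial, can be corrected by base if it has suffered. The step needs the alkene to win over the alkyne and cyclization to win over reduction: the electron-rich 1,1-disubstituted alkene is the polarity-matched partner of the electrophilic radical, bromine abstraction by tin is far faster than stannyl addition to the alkyne, and slow addition keeps the stannane concentration low.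

Step 6
Reactants: 11 (1R,4aS,8aS)-1-(but-3-yn-1-yl)-5,5,8a-trimethyloctahydronaphthalen-2(1H)-one
Product: 13 (1R,4aS,8aS)-1-(but-3-yn-1-yl)-5,5,8a-trimethyl-1,4,4a,5,6,7,8,8a-octahydronaphthalen-2-yl trifluoromethanesulfonate, via lithium enolate 12 (not isolated)
Conditions: LiN(i-Pr)2 (1.05 equiv), THF, −78 °C; then PhNTf2, −78 → 0 °C
Reagents that add atoms: N-phenylbis(trifluoromethanesulfonimide) O=S(=O)(N(c1ccccc1)S(=O)(=O)C(F)(F)F)C(F)(F)F
Why: Kinetic deprotonation at the unhindered C7 methylene (C9 is a methine next to the quaternary C10, and the ketone α-protons are more acidic than the alkyne C–H) followed by O-sulfonylation of the enolate (enol triflate formation) should fix the C7=C8 double bond without touching C9.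

Step 7
Reactants: 13 (1R,4aS,8aS)-1-(but-3-yn-1-yl)-5,5,8a-trimethyl-1,4,4a,5,6,7,8,8a-octahydronaphthalen-2-yl trifluoromethanesulfonate
Product: 14 [(1R,4aS,8aS)-1-(but-3-yn-1-yl)-5,5,8a-trimethyl-1,4,4a,5,6,7,8,8a-octahydronaphthalen-2-yl]methanol
Conditions: Bu3SnCH2OH, Pd(PPh3)4 (5 mol %), LiCl, 1,4-dioxane, 100 °C
Reagents that add atoms: (tributylstannyl)methanol OC[Sn](CCCC)(CCCC)CCCC
Why: In this Migita–Kosugi–Stille coupling, oxidative addition of the enol triflate to zerovalent palladium, chloride exchange, transfer of the hydroxymethyl group from tin and reductive elimination should install C17 as the free allylic alcohol without moving the double bond, and the base-free conditions leave the terminal alkyne alone.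

Step 8
Reactants: 14 [(1R,4aS,8aS)-1-(but-3-yn-1-yl)-5,5,8a-trimethyl-1,4,4a,5,6,7,8,8a-octahydronaphthalen-2-yl]methanol
Product: 17 (5S,9R,10S,13E)-labda-7,13-diene-15,17-diol, via alkenylalane 15 (not isolated), via lithium alanate 16 (not isolated)
Conditions: Me3Al (3.5 equiv), Cp2ZrCl2 (0.25 equiv), CH2Cl2, 0 °C → rt; then n-BuLi, THF, −78 °C; (CH2O)n, −78 °C → rt; aq. potassium sodium tartrate
Reagents that add atoms: trimethylaluminium C[Al](C)C; formaldehyde (as paraformaldehyde) C=O
Why: Negishi zirconium-catalysed carboalumination adds methyl and aluminium syn across the terminal alkyne with methyl on the inner carbon, and the alkenyl alanate reacts with formaldehyde with retention, so the trisubstituted C13=C14 alkene should form as the E isomer only, the allylic hydroxyl being masked in the flask as its aluminium alkoxide.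

Step 9
Reactants: 17 (5S,9R,10S,13E)-labda-7,13-diene-15,17-diol
Product: 18 (5S,9R,10S,13E)-labda-7,13-diene-15,17-diyl diacetate (CNP0257931.1)
Conditions: Ac2O, pyridine, DMAP (cat.), CH2Cl2, rt
Reagents that add atoms: acetic anhydride CC(=O)OC(C)=O
Why: DMAP-catalysed acetylation of both primary allylic alcohols should complete the target without touching a stereocenter.

**Compound list**

1 | β-cyclocitral (2,6,6-trimethylcyclohex-1-ene-1-carbaldehyde) | O=CC1=C(C)CCCC1(C)C | starting material
2 | β-cyclogeraniol ((2,6,6-trimethylcyclohex-1-en-1-yl)methanol) | OCC1=C(C)CCCC1(C)C | intermediate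
3 | hex-5-ynoic acid | OC(=O)CCCC#C | starting material
4 | (2,6,6-trimethylcyclohex-1-en-1-yl)methyl hex-5-ynoate | C#CCCCC(=O)OCC1=C(C)CCCC1(C)C | intermediate
5 | boron ketene acetal of 4 with the (4R,5R)-diazaborolidine, chain cis to O–B (formed in the flask) | C#CCC/C=C(\OB2N(S(=O)(=O)c3cc(cc(c3)C(F)(F)F)C(F)(F)F)[C@H](c3ccccc3)[C@@H](c3ccccc3)N2S(=O)(=O)c2cc(cc(c2)C(F)(F)F)C(F)(F)F)OCC1=C(C)CCCC1(C)C | intermediate
6 | acyloxyborane, the boron carboxylate of 7 (formed in the flask) | O=C(OB2N(S(=O)(=O)c3cc(cc(c3)C(F)(F)F)C(F)(F)F)[C@H](c3ccccc3)[C@@H](c3ccccc3)N2S(=O)(=O)c2cc(cc(c2)C(F)(F)F)C(F)(F)F)[C@H](CCC#C)[C@@]1(C)CCCC(C)(C)C1=C | intermediate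
7 | (2R)-2-[(1R)-1,3,3-trimethyl-2-methylidenecyclohexyl]hex-5-ynoic acid | OC(=O)[C@H](CCC#C)[C@@]1(C)CCCC(C)(C)C1=C | intermediate
8 | (2R)-2-[(1R)-1,3,3-trimethyl-2-methylidenecyclohexyl]hex-5-ynoyl chloride (formed in the flask) | ClC(=O)[C@H](CCC#C)[C@@]1(C)CCCC(C)(C)C1=C | intermediate
9 | (3R)-1-diazo-3-[(1R)-1,3,3-trimethyl-2-methylidenecyclohexyl]hept-6-yn-2-one (formed in the flask) | [N-]=[N+]=CC(=O)[C@H](CCC#C)[C@@]1(C)CCCC(C)(C)C1=C | intermediate
10 | (3R)-1-bromo-3-[(1R)-1,3,3-trimethyl-2-methylidenecyclohexyl]hept-6-yn-2-one | BrCC(=O)[C@H](CCC#C)[C@@]1(C)CCCC(C)(C)C1=C | intermediate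
11 | (1R,4aS,8aS)-1-(but-3-yn-1-yl)-5,5,8a-trimethyloctahydronaphthalen-2(1H)-one | C#CCC[C@H]1C(=O)CC[C@H]2C(C)(C)CCC[C@]12C | intermediate
12 | lithium Δ7-enolate of 11 (formed in the flask) | C#CCC[C@H]1C(O[Li])=CC[C@H]2C(C)(C)CCC[C@]12C | intermediate
13 | (1R,4aS,8aS)-1-(but-3-yn-1-yl)-5,5,8a-trimethyl-1,4,4a,5,6,7,8,8a-octahydronaphthalen-2-yl trifluoromethanesulfonate | C#CCC[C@H]1C(OS(=O)(=O)C(F)(F)F)=CC[C@H]2C(C)(C)CCC[C@]12C | intermediate
14 | [(1R,4aS,8aS)-1-(but-3-yn-1-yl)-5,5,8a-trimethyl-1,4,4a,5,6,7,8,8a-octahydronaphthalen-2-yl]methanol | C#CCC[C@H]1C(CO)=CC[C@H]2C(C)(C)CCC[C@]12C | intermediate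
15 | (E)-alkenyl(dimethyl)alane of 14, C17 oxygen as dimethylaluminium alkoxide (formed in the flask) | C[Al](C)/C=C(\C)CC[C@H]1C(CO[Al](C)C)=CC[C@H]2C(C)(C)CCC[C@]12C | intermediate
16 | lithium butyl(alkenyl)dimethylalanate derived from 15 (formed in the flask) | [Li+].CCCC[Al-](C)(C)/C=C(\C)CC[C@H]1C(CO[Al](C)C)=CC[C@H]2C(C)(C)CCC[C@]12C | intermediate
17 | (5S,9R,10S,13E)-labda-7,13-diene-15,17-diol | OC/C=C(\C)CC[C@H]1C(CO)=CC[C@H]2C(C)(C)CCC[C@]12C | intermediate
18 | (5S,9R,10S,13E)-labda-7,13-diene-15,17-diyl diacetate | CC(=O)OC/C=C(\C)CC[C@H]1C(COC(C)=O)=CC[C@H]2C(C)(C)CCC[C@]12C | target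

**Step count and risks**

Total step count: 9. Longest linear sequence: 9 steps (1 → 18); 3 enters in step 2.

Steps most likely to fail:

Step 3. The [3,3] shift onto the fully substituted ring carbon may be slow, so that ionization of the allylic ester by the Lewis-acidic borane, bromoboration of the alkyne or loss of enantiofacial control can compete. Fallback (thermal rearrangement without reagent control, then resolution; sets out from 4 and comes back at 7): soft enolization of 4 with Me3SiOTf and Et3N in toluene at 0 °C should give the trimethylsilyl ketene acetal F1. Heating to 80–110 °C rearranges it to the racemic trimethylsilyl ester F2, and aqueous acid releases 7 together with its enantiomer, the (2S,1′S)-acid F3. Crystallization of the 1-phenylethylammonium salt of 7 F4 and acidification return 7; the enantiomer of 1-phenylethylamine that makes the salt of 7 the less soluble one is used.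

Step 5. The α-keto radical may be reduced before it cyclizes, tin or carbon radicals may add to the alkyne, or hydrogen transfer to C5 may be unselective. Fallback (polar closure of the same bond by aldol condensation; sets out from 7 and comes back at 13): MeLi (3.3 equiv, THF, 0 °C) converts 7 into the methyl ketone (3R)-3-[(1R)-1,3,3-trimethyl-2-methylidenecyclohexyl]hept-6-yn-2-one F5. Epoxidation of the exocyclic alkene (mCPBA, NaHCO3, CH2Cl2) gives the spiro-epoxide F6, and Meinwald rearrangement (BF3·OEt2, CH2Cl2, −78 °C) gives the keto aldehyde F7. KOH in MeOH closes ring B by intramolecular aldol condensation and equilibrates C5 and C9, which should give the trans-fused enone F8. Conjugate reduction with LiBH(s-Bu)3 in THF at −78 °C and trapping of the enolate with PhNTf2 give 13.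

Step 7. Transmetalation at the hindered enol triflate may be slow, so that reduction of the triflate or insertion of the alkyne into the vinylpalladium species competes. Fallback (carbonylation, then reduction; sets out from 13 and comes back at 14): Pd(OAc)2, 1,3-bis(diphenylphosphino)propane, CO (1 atm), MeOH, Et3N, DMF, 60 °C should give the methyl ester F9, and i-Bu2AlH in CH2Cl2 at −78 °C reduces it to 14.

**Further compounds**

F1 | step 3 | trimethylsilyl ketene acetal of 4 (E/Z mixture) | C#CCCC=C(O[Si](C)(C)C)OCC1=C(C)CCCC1(C)C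
F2 | step 3 | racemic trimethylsilyl 2-(1,3,3-trimethyl-2-methylidenecyclohexyl)hex-5-ynoate (the enantiomer that leads to 7 is drawn) | C[Si](C)(C)OC(=O)[C@H](CCC#C)[C@@]1(C)CCCC(C)(C)C1=C
F3 | step 3 | (2S)-2-[(1S)-1,3,3-trimethyl-2-methylidenecyclohexyl]hex-5-ynoic acid (enantiomer of 7) | OC(=O)[C@@H](CCC#C)[C@]1(C)CCCC(C)(C)C1=C
F4 | step 3 | 1-phenylethylammonium salt of 7 (the amine, a single enantiomer, is drawn without its configuration) | CC([NH3+])c1ccccc1.[O-]C(=O)[C@H](CCC#C)[C@@]1(C)CCCC(C)(C)C1=C
F5 | step 5 | (3R)-3-[(1R)-1,3,3-trimethyl-2-methylidenecyclohexyl]hept-6-yn-2-one | CC(=O)[C@H](CCC#C)[C@@]1(C)CCCC(C)(C)C1=C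
F6 | step 5 | (3R)-3-(4,8,8-trimethyl-1-oxaspiro[2.5]octan-4-yl)hept-6-yn-2-one (epimers at the spiro carbon) | CC(=O)[C@H](CCC#C)[C@@]1(C)CCCC(C)(C)C12CO2
F7 | step 5 | 2,2,6-trimethyl-6-[(3R)-2-oxohept-6-yn-3-yl]cyclohexane-1-carbaldehyde (epimers at the formyl-bearing carbon) | CC(=O)[C@H](CCC#C)[C@@]1(C)CCCC(C)(C)C1C=O
F8 | step 5 | (1R,4aS,8aS)-1-(but-3-yn-1-yl)-5,5,8a-trimethyl-4a,5,6,7,8,8a-hexahydronaphthalen-2(1H)-one | C#CCC[C@H]1C(=O)C=C[C@H]2C(C)(C)CCC[C@]12C
F9 | step 7 | methyl (1R,4aS,8aS)-1-(but-3-yn-1-yl)-5,5,8a-trimethyl-1,4,4a,5,6,7,8,8a-octahydronaphthalene-2-carboxylate | C#CCC[C@H]1C(C(=O)OC)=CC[C@H]2C(C)(C)CCC[C@]12C
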